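**Retrosynthetic overview**
- Feature: ring A carries four contiguous stereocentres, C3 (ester carbinol), C4 (CHMe), C5 (quaternary CMe) and C10 (ring-fusion CH) in eremophilane numbering. The cis C4/C5 methyl pair is the methyl pair of an (E)-2-methylbut-2-enoyl (tigloyl) group, so ring A is read as a Diels–Alder cyclohexene.
- Late disconnections: the C8/C9 acetonide, both Z-enoates (double semi-hydrogenation of a bis-ynoate) and the C3–O acyl bond. C3 is corrected through the 1-en-3-one, and the helper carbonyl at C6 is removed by Barton–McCombie deoxygenation.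
- Key disconnection: C3–C4 and C5–C10, by a type 1 intramolecular Diels–Alder reaction of tigloyl ketone 22. The dienophile is C4=C5 activated by C6=O, the diene is C3=C2–C1=C10 with a silyloxy group on C3, and the tether is C6–C9.
- Triene 22: C5–C6 by Nozaki–Hiyama–Kishi coupling, C7–C8 by Z-allylboration of a malate-derived α-silyloxy aldehyde (C9 from the chiral pool) with the isoprene bis(boronate), and C1=C2 by Wittig olefination.
- Ring order: before step 15 only the dioxolane protecting ring exists. Rings A and B are closed together in step 15.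

Key step: step 15

Remark: atoms carry eremophilane numbers from the first acyclic intermediate on, and dimethyl (S)-malate (the commercial diester of (S)-malic acid), (E)-2-bromobut-2-ene and (S)-pent-1-yn-3-ol are assumed to be bought as single isomers.

**Route**

Step 1
Reactants: 1 dimethyl (S)-malate
Product: 2 methyl (3S)-3,4-dihydroxybutanoate
Conditions: BH3·SMe2 (1.05 equiv), NaBH4 (5 mol %), THF, 0 °C → rt; MeOH
Reagents that add atoms: none
Why: Hydroxyl-directed borane reduction, in which the free hydroxyl binds boron and hydride reaches only the neighbouring ester through a five-membered chelate, so C8 becomes CH2OH while the C1 ester and the malate stereocentre (future C9, S) stay untouched.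

Step 2
Reactants: 2 methyl (3S)-3,4-dihydroxybutanoate
Product: 3 methyl (3S)-3,4-bis(triethylsilyloxy)butanoate
Conditions: Et3SiCl (2.3 equiv), imidazole, CH2Cl2, 0 °C → rt
Reagents that add atoms: chlorotriethylsilane, CC[Si](Cl)(CC)CC
Why: Standard silyl chloride/imidazole silylation of both hydroxyls, with triethylsilyl chosen because its primary ether can be oxidised directly in step 5 and its secondary ether falls off under the mild acid of step 8.

Step 3
Reactants: 3 methyl (3S)-3,4-bis(triethylsilyloxy)butanoate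
Product: 4 (3S)-3,4-bis(triethylsilyloxy)butanal
Conditions: i-Bu2AlH (1.05 equiv), CH2Cl2, −78 °C; aq. potassium sodium tartrate
Reagents that add atoms: none
Why: Partial ester reduction with i-Bu2AlH, whose tetrahedral aluminium hemiacetal survives at −78 °C and releases the C1 aldehyde only on work-up, which avoids over-reduction and β-elimination of the silyloxy group.

Step 4
Reactants: 4 (3S)-3,4-bis(triethylsilyloxy)butanal; 5 methyl (triphenylphosphoranylidene)acetate
Product: 6 methyl (2E,5S)-5,6-bis(triethylsilyloxy)hex-2-enoate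
Conditions: CH2Cl2, rt
Reagents that add atoms: none
Why: Wittig olefination with a stabilised ylide, which gives the E-enoate (C1=C2, with C3 as the ester carbon) under neutral conditions that leave the β-silyloxy aldehyde intact.

Step 5
Reactants: 6 methyl (2E,5S)-5,6-bis(triethylsilyloxy)hex-2-enoate
Product: 8 methyl (2E,5S)-6-oxo-5-(triethylsilyloxy)hex-2-enoate, via alkoxysulfonium chloride 7 (not isolated)
Conditions: (COCl)2, DMSO, CH2Cl2, −78 → −35 °C; then Et3N, −78 → 0 °C
Reagents that add atoms: none
Why: Swern oxidation run directly on the bis-silyl ether, in which the activated sulfonium salt displaces only the unhindered primary triethylsilyl group and the alkoxysulfonium salt collapses with Et3N to the C8 aldehyde at a temperature where C9 does not epimerise.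

Step 6
Reactants: 9 isoprene; 10 bis(pinacolato)diboron
Product: 11 (Z)-2,2'-(2-methylbut-2-ene-1,4-diyl)bis(4,4,5,5-tetramethyl-1,3,2-dioxaborolane)
Conditions: Pt(PPh3)4 (3 mol %), toluene, 80 °C
Reagents that add atoms: none
Why: 1,4-Diboration of a 1,3-diene catalysed by zerovalent platinum, in which B–B oxidative addition, insertion of s-cis isoprene and reductive elimination from the π-allyl complex deliver the Z-alkene.

Step 7
Reactants: 8 methyl (2E,5S)-6-oxo-5-(triethylsilyloxy)hex-2-enoate; 11 (Z)-isoprene bis(pinacolboronate)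
Product: 12 methyl (2E,5S,6R,7S)-6-hydroxy-8-methyl-7-[(4,4,5,5-tetramethyl-1,3,2-dioxaborolan-2-yl)methyl]-5-(triethylsilyloxy)nona-2,8-dienoate
Conditions: toluene, 0 °C → rt; aq. NaHCO3 work-up
Reagents that add atoms: none
Why: Allylboration through a Zimmerman–Traxler chair, in which the C12 boronate reacts because it is a methallyl unit with an unhindered CH γ-carbon (C7), its Z γ-substituent (CH2Bpin, future C6) sits axial and sets the isopropenyl/OH-anti relation at C7/C8, and the Cornforth-type arrangement of the α-silyloxy aldehyde, which Z-γ-substituted allylboronates follow closely because the alternative suffers a syn-pentane contact, places C8–OH anti to C9–O.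

Step 8
Reactants: 12 allylboration product
Product: 14 methyl (E)-4-[(4S,5R)-2,2-dimethyl-5-{(2S)-3-methyl-1-(pinacolboryl)but-3-en-2-yl}-1,3-dioxolan-4-yl]but-2-enoate, via diol 13 (not isolated)
Conditions: CSA (10 mol %), MeOH, 0 °C; then Me2C(OMe)2, acetone, rt; Et3N
Reagents that add atoms: 2,2-dimethoxypropane, COC(C)(C)OC
Why: Acid-catalysed methanolysis of the secondary triethylsilyl ether followed by transketalisation, and because C6 is still masked as a C–B bond only the C8/C9 diol is available, so the cis-dioxolane forms without a competing 1,3-dioxane.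

Step 9
Reactants: 14 acetonide boronate
Product: 15 methyl (E)-4-[(4S,5R)-5-{(2R)-1-hydroxy-3-methylbut-3-en-2-yl}-2,2-dimethyl-1,3-dioxolan-4-yl]but-2-enoate
Conditions: NaBO3·4H2O, THF/H2O, rt
Reagents that add atoms: sodium perborate, [Na+].[Na+].O[B-]1(O)OO[B-](O)(O)OO1
Why: Boronate oxidation (1,2-shift of C6 from boron to oxygen in the peroxoborate) under the nearly neutral perborate conditions that spare the methyl enoate and the ketal and do not touch C7.

Step 10
Reactants: 15 primary alcohol
Product: 16 methyl (E)-4-[(4S,5R)-2,2-dimethyl-5-{(2S)-3-methyl-1-oxobut-3-en-2-yl}-1,3-dioxolan-4-yl]but-2-enoate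
Conditions: Dess–Martin periodinane, NaHCO3, CH2Cl2, 0 °C; used at once
Reagents that add atoms: none
Why: Dess–Martin oxidation under buffered, non-basic conditions, so that C7 is not epimerised, the isopropenyl double bond is not drawn into conjugation and the C8 oxygen is not eliminated.

Step 11
Reactants: 16 C6 aldehyde; 17 (E)-2-bromobut-2-ene
Product: 19 methyl (E)-4-[(4S,5R)-5-{(3R,5E)-4-hydroxy-2,5-dimethylhepta-1,5-dien-3-yl}-2,2-dimethyl-1,3-dioxolan-4-yl]but-2-enoate (C6 carbinol epimers), via alkenylchromium dichloride 18 (not isolated)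
Conditions: CrCl2 (5 equiv), NiCl2 (2 mol %), DMF, rt
Reagents that add atoms: none
Why: Nozaki–Hiyama–Kishi coupling, in which the alkenylchromium reagent forms with retention of the E geometry (methyl groups cis) and adds to the aldehyde only, is too weakly basic to disturb C7 and ignores the enoate, while the new C6 carbinol centre is erased in step 13.

Step 12
Reactants: 19 allylic alcohol enoate
Product: 20 (E)-4-[(4S,5R)-5-{(3R,5E)-4-hydroxy-2,5-dimethylhepta-1,5-dien-3-yl}-2,2-dimethyl-1,3-dioxolan-4-yl]but-2-en-1-ol (C6 epimers)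
Conditions: i-Bu2AlH (3.5 equiv), CH2Cl2, −78 °C; aq. potassium sodium tartrate
Reagents that add atoms: none
Why: 1,2-Reduction of the enoate with i-Bu2AlH gives the E-allylic alcohol at C3 without touching the ketal or the other alkenes.

Step 13
Reactants: 20 bis-allylic diol
Product: 21 (E)-4-[(4S,5R)-5-{(3S,5E)-2,5-dimethyl-4-oxohepta-1,5-dien-3-yl}-2,2-dimethyl-1,3-dioxolan-4-yl]but-2-enal
Conditions: Dess–Martin periodinane (3 equiv), NaHCO3, CH2Cl2, 0 °C → rt
Reagents that add atoms: none
Why: Double Dess–Martin oxidation turns the primary allylic alcohol into the C3 enal and the secondary one into the tigloyl ketone in one buffered operation, which merges the C6 epimers and leaves C7 alone.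

Step 14
Reactants: 21 keto enal
Product: 22 (3S,5E)-3-[(4R,5S)-5-{(1E,3E)-4-(tert-butyldimethylsilyloxy)buta-1,3-dienyl}-2,2-dimethyl-1,3-dioxolan-4-yl]-2,5-dimethylhepta-1,5-dien-4-one
Conditions: t-BuMe2SiOTf (1.1 equiv), Et3N (3 equiv), Et2O, −78 → −30 °C; cold aq. NaHCO3; basic Al2O3
Reagents that add atoms: tert-butyldimethylsilyl trifluoromethanesulfonate, CC(C)(C)[Si](C)(C)OS(=O)(=O)C(F)(F)F
Why: Soft enolisation (silyl triflate/tertiary amine), in which O-silylation of the unhindered s-trans enal and loss of a C10 proton give the E enol ether C2=C3, the bulky dioxolane carbon C9 turns outward during deprotonation and gives E C10=C1, and the hindered ketone, whose only α-proton (C7) is tertiary, should be left alone by one equivalent of triflate in the cold.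

Step 15
Reactants: 22 tigloyl ketone triene
Product: 23 (3S,4R,5R,7S,8R,9S,10R)-3-(tert-butyldimethylsilyloxy)-8,9-(isopropylidenedioxy)eremophila-1,11-dien-6-one (trans-fused; silyloxy group axial and cis to both methyls)
Conditions: degassed toluene (5 mM), BHT, 2,6-di-tert-butyl-4-methylpyridine (0.2 equiv), silylated sealed vessel, 140 °C
Reagents that add atoms: none
Why: Concerted suprafacial [4+2] cycloaddition of the s-cis (1E,3E)-1-silyloxydiene C3=C2–C1=C10 to the tigloyl double bond C4=C5, whose LUMO is lowered by the C6 carbonyl; the closest known reaction type is the thermal type 1 intramolecular Diels–Alder reaction of 1,7,9-decatrien-3-ones. Ring A closes as the new cyclohexene through the bonds C3–C4 and C5–C10, and ring B closes in the same event as a six-membered carbocycle from the tether atoms C6–C9 and the new C5–C10 bond (fused mode, the bridged mode being out of reach for a four-atom tether). The tether joins the oxygenated terminus C3 to the enone β-carbon C4, the reverse of the electronically preferred orientation, so the silyloxy group only raises the diene HOMO, heat is needed, and Lewis acids are left out because they would favour Mukaiyama–Michael attack of C10 on C4 or ionisation of the allylic C9–O bond. C4 and C5 are set by the E geometry of the dienophile (methyls cis), C3 and C10 by the E,E geometry of the diene (H3 and H10 cis), and the two pairs are related by the exo mode, with C6=O turned away from the diene and both methyls under it, which gives the trans ring fusion and an axial silyloxy group cis to the methyls. The absolute sense follows from the chair-like tether in which C9–O and the C7 isopropenyl group are equatorial and only C8–O is axial, since the other exo chair would carry two axial groups. The selectivity needed is exo over endo: in the same chair the endo mode must place the diene axial on C10, syn-axial to the C8 oxygen of the dioxolane, or twist C4=C5 out of conjugation with C6=O, and α-methyl dienophiles lean towards exo in any case, although this preference has not been tested on this substitution pattern.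

Step 16
Reactants: 23 cycloadduct
Product: 24 3-(tert-butyldimethylsilyloxy)-8,9-(isopropylidenedioxy)eremophila-1,11-dien-6-ol (C6 epimers; other centres as in 23)
Conditions: LiAlH4, Et2O, −78 → 0 °C
Reagents that add atoms: none
Why: Hydride reduction of the hindered ketone directly after the cycloaddition removes the only group that acidifies H7, so C7 (set in step 7) is never exposed to base next to a carbonyl, where the isopropenyl group would slip into conjugation or the axial C8 oxygen would be expelled, and either C6 epimer serves.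

Step 17
Reactants: 24 C6 alcohol
Product: 26 O-[3-(tert-butyldimethylsilyloxy)-8,9-(isopropylidenedioxy)eremophila-1,11-dien-6-yl] S-methyl dithiocarbonate, via sodium xanthate 25 (not isolated)
Conditions: NaH, imidazole (cat.), CS2, THF, 0 °C → rt; then MeI
Reagents that add atoms: carbon disulfide, S=C=S; iodomethane, CI
Why: Xanthate formation, in which the small electrophile CS2 can reach the neopentyl-type alkoxide and S-methylation fixes the radical precursor, while silyl ether, ketal and alkenes are inert.

Step 18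
Reactants: 26 xanthate
Product: 27 (3S,4R,5R,7S,8R,9S,10R)-3-(tert-butyldimethylsilyloxy)-8,9-(isopropylidenedioxy)eremophila-1,11-diene
Conditions: n-Bu3SnH (3 equiv, 0.5 M), AIBN, toluene, 85 °C
Reagents that add atoms: none
Why: Barton–McCombie deoxygenation, in which a high stannane concentration traps the secondary C6 radical before reversible 3-exo attack on the isopropenyl group can lead to 1,2-vinyl migration, and the temperature stays below that of Chugaev elimination.

Step 19
Reactants: 27 silyl ether
Product: 28 (3S,4R,5R,7S,8R,9S,10R)-8,9-(isopropylidenedioxy)eremophila-1,11-dien-3-ol (axial allylic alcohol)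
Conditions: n-Bu4NF, THF, rt → 40 °C
Reagents that add atoms: none
Why: Fluoride-induced cleavage of the Si–O bond, which is orthogonal to the ketal and the alkenes.

Step 20
Reactants: 28 allylic alcohol
Product: 29 (4R,5S,7S,8R,9S,10R)-8,9-(isopropylidenedioxy)eremophila-1,11-dien-3-one
Conditions: Dess–Martin periodinane, NaHCO3, CH2Cl2, 0 °C
Reagents that add atoms: none
Why: Dess–Martin oxidation deliberately erases the wrong C3 centre under base-free conditions, so that the equatorial C4 methyl stays and the γ-proton at C10, whose removal would expel the C9 oxygen, is not touched.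

Step 21
Reactants: 29 enone
Product: 31 (3R,4R,5R,7S,8R,9S,10R)-8,9-(isopropylidenedioxy)eremophil-11-en-3-ol (equatorial alcohol trans to the C4 methyl), via saturated 3-ketone 30 (not isolated)
Conditions: Li (limited excess), NH3(l)/THF, EtOH, −78 → −33 °C; NH4Cl
Reagents that add atoms: none
Why: Dissolving-metal reduction, in which the enone is taken to the C2=C3 enolate, ethanol releases ketone 30 and its ketyl is protonated to the more stable equatorial alcohol (3R), whereas hydride reagents would be forced onto the equatorial trajectory by the syn-axial C5 methyl and would return the axial alcohol, and the isolated isopropenyl group and the ketal are inert.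

Step 22
Reactants: 32 (S)-pent-1-yn-3-ol
Product: 33 (S)-tert-butyl(dimethyl)(pent-1-yn-3-yloxy)silane
Conditions: t-BuMe2SiCl, imidazole, DMF, rt
Reagents that add atoms: tert-butyldimethylsilyl chloride, CC(C)(C)[Si](C)(C)Cl
Why: Standard silylation masks the carbinol, whose S configuration is that of C4' of the side chain, for the acetylide chemistry.

Step 23
Reactants: 33 silyl ether
Product: 35 tert-butyl (4S)-4-(tert-butyldimethylsilyloxy)hex-2-ynoate, via lithium acetylide 34 (not isolated)
Conditions: n-BuLi, THF, −78 °C; then Boc2O, −78 → 0 °C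
Reagents that add atoms: di-tert-butyl dicarbonate, CC(C)(C)OC(=O)OC(=O)OC(C)(C)C
Why: Acylation of a lithium acetylide with a dicarbonate installs the C1' carboxyl directly as an acid-labile tert-butyl ester.

Step 24
Reactants: 35 silyl ynoate
Product: 36 tert-butyl (4S)-4-hydroxyhex-2-ynoate
Conditions: HF·pyridine, THF, 0 °C → rt
Reagents that add atoms: none
Why: Buffered fluoride desilylation avoids the base-induced alkyne–allene isomerisation that would racemise the propargylic centre.

Step 25
Reactants: 36 hydroxy ynoate; 37 hex-2-ynoic acid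
Product: 38 tert-butyl (4S)-4-(hex-2-ynoyloxy)hex-2-ynoate
Conditions: DCC, DMAP (10 mol %), CH2Cl2, 0 °C
Reagents that add atoms: none
Why: Steglich esterification acylates oxygen with retention at C4', and both unsaturations are kept as alkynes so that no Z-enoate has to pass through acyl-transfer catalysis.

Step 26
Reactants: 38 diester
Product: 39 (4S)-4-(hex-2-ynoyloxy)hex-2-ynoic acid
Conditions: CF3CO2H/CH2Cl2 (1:4), 0 °C → rt
Reagents that add atoms: none
Why: Acidolysis of the tert-butyl ester by loss of isobutene leaves the secondary propargylic ester intact, because the electron-poor alkyne does not support ionisation at C4'.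

Step 27
Reactants: 31 C3 alcohol; 39 side-chain acid
Product: 40 (3R,4R,5R,7S,8R,9S,10R)-8,9-(isopropylidenedioxy)eremophil-11-en-3-yl (4S)-4-(hex-2-ynoyloxy)hex-2-ynoate
Conditions: DCC, DMAP (20 mol %), CH2Cl2, 0 °C → rt
Reagents that add atoms: none
Why: Steglich esterification of the equatorial C3 alcohol with retention, carried out at the alkyne level because a Z-enoic acid would isomerise to E under DMAP catalysis and a free Z-4-hydroxy enoate would lactonise.

Step 28
Reactants: 40 bis-ynoate
Product: 41 8,9-(isopropylidenedioxy)eremophil-11-en-3-yl (2Z,4S)-4-[(2Z)-hex-2-enoyloxy]hex-2-enoate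
Conditions: H2 (1 atm), Pd/CaCO3–Pb(OAc)2 (Lindlar catalyst), quinoline, EtOAc, rt, stopped after uptake of 2 equiv
Reagents that add atoms: none
Why: Lindlar semi-hydrogenation delivers H2 syn to both conjugated alkynes and sets both Z-enoates at once, while the 1,1-disubstituted isopropenyl alkene is not reduced on the poisoned catalyst.

Step 29
Reactants: 41 acetonide
Product: 42 (3R,4R,5R,7S,8R,9S,10R)-8,9-dihydroxyeremophil-11-en-3-yl (2Z,4S)-4-[(2Z)-hex-2-enoyloxy]hex-2-enoate (CNP0271544.1)
Conditions: AcOH/H2O (4:1), 40 °C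
Reagents that add atoms: none
Why: Mild acid-catalysed ketal hydrolysis frees the cis C8/C9 diol without protonating the isopropenyl group or isomerising the Z-enoates, and acyl migration is excluded because the C3 ester is remote from the diol.

**Compound list**
1 | dimethyl (S)-malate | COC(=O)C[C@H](O)C(=O)OC | starting material
2 | methyl (3S)-3,4-dihydroxybutanoate | COC(=O)C[C@H](O)CO | intermediate
3 | methyl (3S)-3,4-bis(triethylsilyloxy)butanoate | COC(=O)C[C@H](O[Si](CC)(CC)CC)CO[Si](CC)(CC)CC | intermediate
4 | (3S)-3,4-bis(triethylsilyloxy)butanal | O=CC[C@H](O[Si](CC)(CC)CC)CO[Si](CC)(CC)CC | intermediate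
5 | methyl (triphenylphosphoranylidene)acetate | COC(=O)C=P(c1ccccc1)(c1ccccc1)c1ccccc1 | starting material
6 | methyl (2E,5S)-5,6-bis(triethylsilyloxy)hex-2-enoate | COC(=O)/C=C/C[C@H](O[Si](CC)(CC)CC)CO[Si](CC)(CC)CC | intermediate
7 | alkoxysulfonium chloride of the C8 oxygen (not isolated) | COC(=O)/C=C/C[C@H](O[Si](CC)(CC)CC)CO[S+](C)C.[Cl-] | intermediate
8 | methyl (2E,5S)-6-oxo-5-(triethylsilyloxy)hex-2-enoate | COC(=O)/C=C/C[C@H](O[Si](CC)(CC)CC)C=O | intermediate
9 | isoprene | C=CC(C)=C | starting material
10 | bis(pinacolato)diboron | CC1(C)OB(OC1(C)C)B1OC(C)(C)C(C)(C)O1 | starting material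
11 | (Z)-2,2'-(2-methylbut-2-ene-1,4-diyl)bis(4,4,5,5-tetramethyl-1,3,2-dioxaborolane) | CC1(C)OB(C/C(C)=C\CB2OC(C)(C)C(C)(C)O2)OC1(C)C | intermediate
12 | methyl (2E,5S,6R,7S)-6-hydroxy-8-methyl-7-[(pinacolboryl)methyl]-5-(triethylsilyloxy)nona-2,8-dienoate | CC1(C)OB(C[C@@H](C(C)=C)[C@@H](O)[C@@H](O[Si](CC)(CC)CC)C/C=C/C(=O)OC)OC1(C)C | intermediate
13 | methyl (2E,5S,6R,7S)-5,6-dihydroxy-8-methyl-7-[(pinacolboryl)methyl]nona-2,8-dienoate (not isolated) | CC1(C)OB(C[C@@H](C(C)=C)[C@@H](O)[C@@H](O)C/C=C/C(=O)OC)OC1(C)C | intermediate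
14 | C8/C9 acetonide with C6–Bpin and C3 methyl enoate (7S,8R,9S) | CC1(C)OB(C[C@@H](C(C)=C)[C@H]2OC(C)(C)O[C@H]2C/C=C/C(=O)OC)OC1(C)C | intermediate
15 | C6 primary alcohol, acetonide, methyl enoate (7R,8R,9S) | OC[C@@H](C(C)=C)[C@H]1OC(C)(C)O[C@H]1C/C=C/C(=O)OC | intermediate
16 | C6 aldehyde, acetonide, methyl enoate (7S,8R,9S) | O=C[C@@H](C(C)=C)[C@H]1OC(C)(C)O[C@H]1C/C=C/C(=O)OC | intermediate
17 | (E)-2-bromobut-2-ene | C/C=C(\C)Br | starting material
18 | (E)-but-2-en-2-ylchromium dichloride (not isolated) | C/C=C(\C)[Cr](Cl)Cl | intermediate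
19 | C6 allylic alcohol (epimers), acetonide, methyl enoate | C/C=C(\C)C(O)[C@@H](C(C)=C)[C@H]1OC(C)(C)O[C@H]1C/C=C/C(=O)OC | intermediate
20 | C3/C6 bis-allylic diol (C6 epimers), acetonide | C/C=C(\C)C(O)[C@@H](C(C)=C)[C@H]1OC(C)(C)O[C@H]1C/C=C/CO | intermediate
21 | tigloyl ketone enal, acetonide (7S,8R,9S) | C/C=C(\C)C(=O)[C@@H](C(C)=C)[C@H]1OC(C)(C)O[C@H]1C/C=C/C=O | intermediate
22 | tigloyl ketone triene with (1E,3E)-silyl dienol ether (7S,8R,9S) | C/C=C(\C)C(=O)[C@@H](C(C)=C)[C@H]1OC(C)(C)O[C@H]1/C=C/C=C/O[Si](C)(C)C(C)(C)C | intermediate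
23 | (3S,4R,5R,7S,8R,9S,10R)-3-(tert-butyldimethylsilyloxy)-8,9-(isopropylidenedioxy)eremophila-1,11-dien-6-one | C=C(C)[C@@H]1C(=O)[C@]2(C)[C@@H](C)[C@@H](O[Si](C)(C)C(C)(C)C)C=C[C@H]2[C@@H]3OC(C)(C)O[C@H]13 | intermediate
24 | 6-ol of 23 (C6 epimers) | C=C(C)[C@@H]1C(O)[C@]2(C)[C@@H](C)[C@@H](O[Si](C)(C)C(C)(C)C)C=C[C@H]2[C@@H]3OC(C)(C)O[C@H]13 | intermediate
25 | sodium xanthate of 24 (not isolated) | C=C(C)[C@@H]1C(OC(=S)[S-])[C@]2(C)[C@@H](C)[C@@H](O[Si](C)(C)C(C)(C)C)C=C[C@H]2[C@@H]3OC(C)(C)O[C@H]13.[Na+] | intermediate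
26 | S-methyl xanthate of 24 | C=C(C)[C@@H]1C(OC(=S)SC)[C@]2(C)[C@@H](C)[C@@H](O[Si](C)(C)C(C)(C)C)C=C[C@H]2[C@@H]3OC(C)(C)O[C@H]13 | intermediate
27 | (3S,4R,5R,7S,8R,9S,10R)-3-(tert-butyldimethylsilyloxy)-8,9-(isopropylidenedioxy)eremophila-1,11-diene | C=C(C)[C@@H]1C[C@]2(C)[C@@H](C)[C@@H](O[Si](C)(C)C(C)(C)C)C=C[C@H]2[C@@H]3OC(C)(C)O[C@H]13 | intermediate
28 | (3S,4R,5R,7S,8R,9S,10R)-8,9-(isopropylidenedioxy)eremophila-1,11-dien-3-ol | C=C(C)[C@@H]1C[C@]2(C)[C@@H](C)[C@@H](O)C=C[C@H]2[C@@H]3OC(C)(C)O[C@H]13 | intermediate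
29 | (4R,5S,7S,8R,9S,10R)-8,9-(isopropylidenedioxy)eremophila-1,11-dien-3-one | C=C(C)[C@@H]1C[C@]2(C)[C@@H](C)C(=O)C=C[C@H]2[C@@H]3OC(C)(C)O[C@H]13 | intermediate
30 | (4R,5S,7S,8R,9S,10R)-8,9-(isopropylidenedioxy)eremophil-11-en-3-one (not isolated) | C=C(C)[C@@H]1C[C@]2(C)[C@@H](C)C(=O)CC[C@H]2[C@@H]3OC(C)(C)O[C@H]13 | intermediate
31 | (3R,4R,5R,7S,8R,9S,10R)-8,9-(isopropylidenedioxy)eremophil-11-en-3-ol | C=C(C)[C@@H]1C[C@]2(C)[C@@H](C)[C@H](O)CC[C@H]2[C@@H]3OC(C)(C)O[C@H]13 | intermediate
32 | (S)-pent-1-yn-3-ol | CC[C@H](O)C#C | starting material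
33 | (S)-tert-butyl(dimethyl)(pent-1-yn-3-yloxy)silane | CC[C@H](O[Si](C)(C)C(C)(C)C)C#C | intermediate
34 | lithium acetylide of 33 (not isolated) | CC[C@H](O[Si](C)(C)C(C)(C)C)C#C[Li] | intermediate
35 | tert-butyl (4S)-4-(tert-butyldimethylsilyloxy)hex-2-ynoate | CC[C@H](O[Si](C)(C)C(C)(C)C)C#CC(=O)OC(C)(C)C | intermediate
36 | tert-butyl (4S)-4-hydroxyhex-2-ynoate | CC[C@H](O)C#CC(=O)OC(C)(C)C | intermediate
37 | hex-2-ynoic acid | CCCC#CC(=O)O | starting material
38 | tert-butyl (4S)-4-(hex-2-ynoyloxy)hex-2-ynoate | CC[C@H](OC(=O)C#CCCC)C#CC(=O)OC(C)(C)C | intermediate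
39 | (4S)-4-(hex-2-ynoyloxy)hex-2-ynoic acid | CC[C@H](OC(=O)C#CCCC)C#CC(=O)O | intermediate
40 | 8,9-(isopropylidenedioxy)eremophil-11-en-3-yl (4S)-4-(hex-2-ynoyloxy)hex-2-ynoate | C=C(C)[C@@H]1C[C@]2(C)[C@@H](C)[C@H](OC(=O)C#C[C@H](CC)OC(=O)C#CCCC)CC[C@H]2[C@@H]3OC(C)(C)O[C@H]13 | intermediate
41 | 8,9-(isopropylidenedioxy)eremophil-11-en-3-yl (2Z,4S)-4-[(2Z)-hex-2-enoyloxy]hex-2-enoate | C=C(C)[C@@H]1C[C@]2(C)[C@@H](C)[C@H](OC(=O)/C=C\[C@H](CC)OC(=O)/C=C\CCC)CC[C@H]2[C@@H]3OC(C)(C)O[C@H]13 | intermediate
42 | CNP0271544.1, (3R,4R,5R,7S,8R,9S,10R)-8,9-dihydroxyeremophil-11-en-3-yl (2Z,4S)-4-[(2Z)-hex-2-enoyloxy]hex-2-enoate | C=C(C)[C@@H]1C[C@]2(C)[C@@H](C)[C@H](OC(=O)/C=C\[C@H](CC)OC(=O)/C=C\CCC)CC[C@H]2[C@H](O)[C@@H]1O | target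

**Step count**
Total step count: 29.
Longest linear sequence: 23 steps (steps 1–5, 7–21 and 27–29).

**Steps most likely to fail**

1. Step 15.
The endo mode may compete and lead to cis ring fusion. The cycloaddition may also be slower than thermal decay of the dienol ether, because the tether overrides the polarity of the diene.
The fallback moves the activating carbonyl from the tether onto C4, so that the endo rule and trans fusion coincide and C3–O meets the acceptor-bearing carbon.
It sets out from 15. Appel iodination (I2, PPh3, imidazole) gives the primary iodide F1, and zinc insertion (Zn dust, LiCl, THF) gives the alkylzinc iodide F2.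
Negishi coupling [Pd(PPh3)4] of F2 with tert-butyl (E)-3-(trifluoromethylsulfonyloxy)but-2-enoate F3 (from tert-butyl acetoacetate, Tf2O and aqueous Me4NOH) gives the diester F4, in which C6 is already CH2.
i-Bu2AlH (2 equiv, −78 °C) reduces only the unhindered methyl enoate to the allylic alcohol F5. MnO2 then gives the enal F6, and t-BuMe2SiOTf/Et3N gives the trienoate F7.
Thermal cyclisation of F7, a member of the known 2,8,10-undecatrienoate class of type 1 intramolecular Diels–Alder reactions, should give the trans-fused C4 ester F8.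
LiAlH4 gives the carbinol F9 and MsCl/Et3N gives the mesylate F10. LiEt3BH then turns the C4 substituent into methyl, and the route is rejoined at 27.

2. Step 14.
The triflate may also enolise the C6 ketone, with loss of the C7 configuration and a shift of the isopropenyl double bond. γ-Deprotonation may give some Z geometry at C10=C1, and the allylic C9–O bond may ionise.
The fallback builds the dienol ether before the ketone exists. It sets out from 20.
TEMPO/PhI(OAc)2 oxidises only the primary allylic alcohol to the hydroxy enal F11, and Ac2O/pyridine gives the acetoxy enal F12.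
t-BuMe2SiOTf/Et3N gives the acetoxy dienol ether F13, at which stage geometric isomers can be removed.
i-Bu2AlH (−78 °C) cleaves the acetate to the hydroxy dienol ether F14, and neutral MnO2 oxidises the C6 allylic alcohol. The route is rejoined at 22.

3. Step 7.
The second allylboron unit (boron on C6, γ-carbon C11) may react and create the quaternary regioisomer, or the facial bias of the aldehyde may be eroded.

**Further compounds**
F1 | step 15 | C6 primary iodide, acetonide, methyl enoate | IC[C@@H](C(C)=C)[C@H]1OC(C)(C)O[C@H]1C/C=C/C(=O)OC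
F2 | step 15 | C6 alkylzinc iodide | I[Zn]C[C@@H](C(C)=C)[C@H]1OC(C)(C)O[C@H]1C/C=C/C(=O)OC
F3 | step 15 | tert-butyl (E)-3-(trifluoromethylsulfonyloxy)but-2-enoate | CC(C)(C)OC(=O)/C=C(\C)OS(=O)(=O)C(F)(F)F
F4 | step 15 | diester with tert-butyl (E)-3-methylenoate (C4=C5) and methyl enoate (C1=C2) | CC(C)(C)OC(=O)/C=C(\C)C[C@@H](C(C)=C)[C@H]1OC(C)(C)O[C@H]1C/C=C/C(=O)OC
F5 | step 15 | C3 allylic alcohol of F4 | CC(C)(C)OC(=O)/C=C(\C)C[C@@H](C(C)=C)[C@H]1OC(C)(C)O[C@H]1C/C=C/CO
F6 | step 15 | C3 enal of F4 | CC(C)(C)OC(=O)/C=C(\C)C[C@@H](C(C)=C)[C@H]1OC(C)(C)O[C@H]1C/C=C/C=O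
F7 | step 15 | trienoate with (1E,3E)-silyl dienol ether | CC(C)(C)OC(=O)/C=C(\C)C[C@@H](C(C)=C)[C@H]1OC(C)(C)O[C@H]1/C=C/C=C/O[Si](C)(C)C(C)(C)C
F8 | step 15 | trans-fused adduct with C4 tert-butyl ester | C=C(C)[C@@H]1C[C@]2(C)[C@@H](C(=O)OC(C)(C)C)[C@@H](O[Si](C)(C)C(C)(C)C)C=C[C@H]2[C@@H]3OC(C)(C)O[C@H]13
F9 | step 15 | C4 hydroxymethyl compound | C=C(C)[C@@H]1C[C@]2(C)[C@@H](CO)[C@@H](O[Si](C)(C)C(C)(C)C)C=C[C@H]2[C@@H]3OC(C)(C)O[C@H]13
F10 | step 15 | C4 mesyloxymethyl compound | C=C(C)[C@@H]1C[C@]2(C)[C@@H](COS(C)(=O)=O)[C@@H](O[Si](C)(C)C(C)(C)C)C=C[C@H]2[C@@H]3OC(C)(C)O[C@H]13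
F11 | step 14 | C6 hydroxy enal (C6 epimers) | C/C=C(\C)C(O)[C@@H](C(C)=C)[C@H]1OC(C)(C)O[C@H]1C/C=C/C=O
F12 | step 14 | C6 acetoxy enal | C/C=C(\C)C(OC(C)=O)[C@@H](C(C)=C)[C@H]1OC(C)(C)O[C@H]1C/C=C/C=O
F13 | step 14 | C6 acetoxy silyl dienol ether | C/C=C(\C)C(OC(C)=O)[C@@H](C(C)=C)[C@H]1OC(C)(C)O[C@H]1/C=C/C=C/O[Si](C)(C)C(C)(C)C
F14 | step 14 | C6 hydroxy silyl dienol ether | C/C=C(\C)C(O)[C@@H](C(C)=C)[C@H]1OC(C)(C)O[C@H]1/C=C/C=C/O[Si](C)(C)C(C)(C)C
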